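**Plan**
- Retrosynthesis (tetralin numbering: C1 aryl-bearing, C2/C3 CH2OH-bearing, C4 = CH2, C4a/C8a ring fusion): take the diol back to an O-benzylated 2,3-diester, cut C1–C8a and re-join C1 to C4. The carbocycle (C1, C2, C3, C4, C4a, C8a) then becomes a cyclobutane (C1–C4), an all-trans head-to-head ferulate dimer (δ-truxinate), which is cut across C2–C3 and C1–C4 into two O-benzylferulates on a C2-symmetric threitol tether.
- Enabling feature: C1 and C4 are both benzylic to the same guaiacyl unit and C2/C3 carry like CH2OH groups, so the target is an isomer of a C2-symmetric 1,2-diarylcyclobutane. Its aryl–CH–CH–aryl ring bond is strained and doubly benzylic, the bond that an arene radical cation breaks first.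
- Forward: Knoevenagel–Doebner, double esterification on the tether, intramolecular [2+2] (cyclobutane), radical-cation ring expansion four to six (tetralin ring), LiAlH4 (both CH2OH, tether off), hydrogenolysis.
- Stereochemistry: C2 and C3 come from the tether-controlled photocycloaddition (trans-diester) and are not touched again. C1 is set in the ring expansion, trans to C2. The two aryl-bearing cyclobutane centres are erased (one becomes CH2, one is re-set), so all aryl-epimers converge.

Key step: step 4

Assumption: the threitol acetonide tether is used as the enantiomer that favours the (1S,2S) configuration at the two ester-bearing cyclobutane carbons in step 3; both enantiomers of the diol are commercial and no other step depends on the choice.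

Step 1
Reactants: 1 4-(benzyloxy)-3-methoxybenzaldehyde; 2 malonic acid
Product: 4 (E)-3-[4-(benzyloxy)-3-methoxyphenyl]prop-2-enoic acid, via benzylidenemalonic acid 3 (not isolated)
Conditions: pyridine, piperidine (0.1 equiv), 90 °C; then aq. HCl
Reagents that add atoms: none
Why: Knoevenagel condensation followed by Doebner decarboxylation of the arylidenemalonic acid should give the conjugated acid as the thermodynamically favoured E isomer, the benzyl ether being inert.

Step 2
Reactants: 4 (E)-3-[4-(benzyloxy)-3-methoxyphenyl]prop-2-enoic acid (2.2 equiv); 5 trans-2,2-dimethyl-1,3-dioxolane-4,5-dimethanol (the enantiomer that leads to the 1S,2S series in step 3)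
Product: 7 1,4-bis-O-[(E)-4-benzyloxy-3-methoxycinnamoyl]-2,3-O-isopropylidenethreitol, via mono-ester 6 (not isolated)
Conditions: DCC, DMAP (0.2 equiv), CH2Cl2, 0 °C to rt
Reagents that add atoms: none
Why: Steglich esterification should acylate both primary alcohols of the diol under neutral conditions that leave the acetonide, the benzyl ethers, the E-alkenes and the two template stereocentres unchanged.

Step 3
Reactants: 7 1,4-bis-O-[(E)-4-benzyloxy-3-methoxycinnamoyl]-2,3-O-isopropylidenethreitol
Product: 8 threitol-bridged (1S,2S,3R,4R)-3,4-bis[4-(benzyloxy)-3-methoxyphenyl]cyclobutane-1,2-dicarboxylate (all-trans; ten-membered dilactone)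
Conditions: [Ir(dF(CF3)ppy)2(dtbbpy)]PF6 (1 mol %; dF(CF3)ppy = C,N-cyclometalated 2-(2,4-difluorophenyl)-5-(trifluoromethyl)pyridine, dtbbpy = 4,4'-di-tert-butyl-2,2'-bipyridine), degassed MeCN (5 mM), 450 nm LEDs, rt
Reagents that add atoms: none
Why: Triplet energy transfer to one cinnamate should give a diradical that adds head-to-head to the tethered partner and closes to the cyclobutane (sensitised intramolecular [2+2] photocycloaddition of a 1,4-di-O-cinnamoyl tetritol, a known template class for δ-truxinates); the two ester-bearing centres are set trans and (1S,2S) by the trans-dioxolane template (minor diastereomers removed by chromatography), while the two aryl-bearing centres form trans in the diradical closure but are erased in step 4.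

Step 4
Reactants: 8 threitol-bridged (1S,2S,3R,4R)-3,4-bis[4-(benzyloxy)-3-methoxyphenyl]cyclobutane-1,2-dicarboxylate
Product: 10 threitol-bridged (1R,2S,3S)-7-(benzyloxy)-1-[4-(benzyloxy)-3-methoxyphenyl]-6-methoxy-1,2,3,4-tetrahydronaphthalene-2,3-dicarboxylate, via distonic radical cation 9 (not isolated)
Conditions: 9-mesityl-10-methylacridinium tetrafluoroborate (5 mol %), (PhS)2 (10 mol %), 2,6-lutidine (20 mol %), degassed DCE (0.02 M), 450 nm LEDs, rt
Reagents that add atoms: none
Why: Proposed new method: the excited acridinium oxidises one of the two equivalent benzyloxy(methoxy)arene rings of 8 by one electron, and the cyclobutane bond between the two aryl-bearing carbons (the only ring bond that is strained, doubly benzylic and aligned with both arene π systems) cleaves mesolytically to the distonic 1,4-radical cation 9; its 4-alkoxybenzyl cation is attacked by the arene of the radical terminus at the carbon para to OMe, the arenium ion loses a proton to 2,6-lutidine, and the resulting benzylic radical (the future C4) takes a hydrogen atom from PhSH formed in situ from (PhS)2, the thiyl radical re-oxidising the acridinyl radical so that the isomerisation is redox-neutral. The closest known reaction types are the photoinduced-electron-transfer cyclodimerisation of 1,1-diarylethylenes to 1-aryltetralins (same kind of 1,4-radical cation, same 1,6-closure), the radical-cation ring opening of 1,2-diarylcyclobutanes, the oxidative opening of 1,2-bis(4-hydroxyaryl)cyclobutanes to bis(quinone methides), and acridinium/thiol hydrofunctionalisation for the hydrogen-atom relay. The six-membered ring closes in a 6-endo-trig Friedel–Crafts mode in which the four former cyclobutane carbons are joined by the ipso and ortho carbons of one arene, a ring expansion by two atoms. The only new stereocentre, C1, is controlled by the adjacent C2 centre through a chair-like transition state with the pendant aryl group and both ester arms pseudo-equatorial (1,2-trans, also the outcome of the classical acid cyclisation of lariciresinol-type cations and the thermodynamic arrangement), while C2 and C3 take part in no bond change and are not enolised by the weak hindered base. The step needs cyclisation to outrun a second fragmentation of 9 into two cinnamates and needs para- over ortho-attack: the first is secured by the ester groups (a cinnamate-ester radical cation is a high-energy fragment) and by the tether that keeps any fragment pair together, the second by the methoxy group, which activates the para carbon and crowds the ortho one. No selectivity between the two aryl rings or between aryl-epimers of 8 is needed, because both aryl-bearing carbons are planar in 9 and the two halves are related by the C2 axis, so every isomer should converge on 10.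

Step 5
Reactants: 10 threitol-bridged (1R,2S,3S)-aryltetralin-2,3-dicarboxylate
Product: 11 [(1R,2S,3S)-7-(benzyloxy)-1-[4-(benzyloxy)-3-methoxyphenyl]-6-methoxy-1,2,3,4-tetrahydronaphthalene-2,3-diyl]dimethanol
Conditions: LiAlH4 (4 equiv), THF, 0 °C to rt; then H2O
Reagents that add atoms: none
Why: Hydride reduction of both lactone carbonyls with LiAlH4 should give the two primary alcohols and release the template as its water-soluble diol; reduction outpaces enolisation and the diequatorial trans arrangement is the stable one, so C2 and C3 keep their configuration.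

Step 6
Reactants: 11 [(1R,2S,3S)-7-(benzyloxy)-1-[4-(benzyloxy)-3-methoxyphenyl]-6-methoxy-1,2,3,4-tetrahydronaphthalene-2,3-diyl]dimethanol
Product: 12 (6S,7S,8R)-8-(4-hydroxy-3-methoxyphenyl)-6,7-bis(hydroxymethyl)-3-methoxy-5,6,7,8-tetrahydronaphthalen-2-ol
Conditions: H2 (1 atm), Pd/C (10 wt %), MeOH/EtOAc, rt
Reagents that add atoms: none
Why: Catalytic hydrogenolysis should cleave both aryl benzyl ethers, while the tetralin core has no benzylic C–O bond and its stereocentres and primary alcohols are inert to these conditions.

**Compound list**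
1 | 4-(benzyloxy)-3-methoxybenzaldehyde (O-benzylvanillin) | COc1cc(C=O)ccc1OCc1ccccc1 | starting material
2 | malonic acid | OC(=O)CC(=O)O | starting material
3 | 2-[4-(benzyloxy)-3-methoxybenzylidene]propanedioic acid (formed in situ) | COc1cc(C=C(C(=O)O)C(=O)O)ccc1OCc1ccccc1 | intermediate
4 | (E)-3-[4-(benzyloxy)-3-methoxyphenyl]prop-2-enoic acid (O-benzylferulic acid) | COc1cc(/C=C/C(=O)O)ccc1OCc1ccccc1 | intermediate
5 | trans-2,2-dimethyl-1,3-dioxolane-4,5-dimethanol (2,3-O-isopropylidenethreitol; one enantiomer, threitol stereochemistry not shown in 5–10) | CC1(C)OC(CO)C(CO)O1 | starting material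
6 | [trans-5-(hydroxymethyl)-2,2-dimethyl-1,3-dioxolan-4-yl]methyl (E)-3-[4-(benzyloxy)-3-methoxyphenyl]prop-2-enoate (mono-ester, formed in situ) | CC1(C)OC(CO)C(COC(=O)/C=C/c2ccc(OCc3ccccc3)c(OC)c2)O1 | intermediate
7 | (trans-2,2-dimethyl-1,3-dioxolane-4,5-diyl)bis(methylene) bis{(E)-3-[4-(benzyloxy)-3-methoxyphenyl]prop-2-enoate} | CC1(C)OC(COC(=O)/C=C/c2ccc(OCc3ccccc3)c(OC)c2)C(COC(=O)/C=C/c2ccc(OCc3ccccc3)c(OC)c2)O1 | intermediate
8 | ten-membered dilactone of all-trans (1S,2S,3R,4R)-3,4-bis[4-(benzyloxy)-3-methoxyphenyl]cyclobutane-1,2-dicarboxylic acid with diol 5 | COc1cc([C@@H]2[C@@H](c3ccc(OCc4ccccc4)c(OC)c3)[C@H](C(=O)OCC5OC(C)(C)OC5CO6)[C@H]2C6=O)ccc1OCc1ccccc1 | intermediate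
9 | ring-opened distonic 1,4-radical cation of 8 (aryl–CH–CH–aryl bond broken; one ArCH cation, one ArCH radical; formed in situ) | COc1cc([CH][C@H](C(=O)OCC5OC(C)(C)OC5CO6)[C@H]([CH+]c2ccc(OCc3ccccc3)c(OC)c2)C6=O)ccc1OCc1ccccc1 | intermediate
10 | ten-membered dilactone of (1R,2S,3S)-7-(benzyloxy)-1-[4-(benzyloxy)-3-methoxyphenyl]-6-methoxy-1,2,3,4-tetrahydronaphthalene-2,3-dicarboxylic acid with diol 5 | COc1cc([C@@H]2c3cc(OCc4ccccc4)c(OC)cc3C[C@H](C(=O)OCC5OC(C)(C)OC5CO6)[C@H]2C6=O)ccc1OCc1ccccc1 | intermediate
11 | [(1R,2S,3S)-7-(benzyloxy)-1-[4-(benzyloxy)-3-methoxyphenyl]-6-methoxy-1,2,3,4-tetrahydronaphthalene-2,3-diyl]dimethanol | COc1cc([C@@H]2c3cc(OCc4ccccc4)c(OC)cc3C[C@H](CO)[C@H]2CO)ccc1OCc1ccccc1 | intermediate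
12 | (6S,7S,8R)-8-(4-hydroxy-3-methoxyphenyl)-6,7-bis(hydroxymethyl)-3-methoxy-5,6,7,8-tetrahydronaphthalen-2-ol ((1R,2S,3S) in tetralin numbering) | COc1cc([C@@H]2c3cc(O)c(OC)cc3C[C@H](CO)[C@H]2CO)ccc1O | target

Total step count: 6. Longest linear sequence: 6 steps (1 to 12).

**Steps most likely to fail**

1. Step 4 (proposed new method). After the mesolytic opening, the 1,4-radical cation may fragment a second time across the bond between the two ester-bearing carbons (cycloreversion to the tethered dicinnamate) faster than it cyclises. That would cost material, or configuration at C2/C3 on re-addition. Acid released in the cycle may also strip the acetonide. The fallback uses known polar chemistry, sets out from 8 and returns at 12. LiAlH4 reduction of 8 gives the cyclobutane diol [(1S,2S,3R,4R)-3,4-bis(4-benzyloxy-3-methoxyphenyl)cyclobutane-1,2-diyl]dimethanol F1. Hydrogenolysis (H2, Pd/C) gives the bis-phenol [(1S,2S,3R,4R)-3,4-bis(4-hydroxy-3-methoxyphenyl)cyclobutane-1,2-diyl]dimethanol F2. Oxidation with FeCl3·6H2O in aqueous acetone opens the 1,2-bis(4-hydroxyaryl)cyclobutane to the (2S,3S)-bis(quinone methide) F3 (not isolated). Both hydroxymethyl groups trap it to give the furofuran (7R,7'R,8S,8'S)-pinoresinol F4. Controlled hydrogenolysis of one benzylic C–O bond (H2, Pd/C) gives (7R,8S,8'S)-lariciresinol F5. Dilute methanolic HCl should convert F5 into 12 by the classical benzylic-cation Friedel–Crafts cyclisation.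

2. Step 3. The template may give poor facial selectivity, or the tethered 1,4-diradical may close to the cis-diester because the ten-membered trans-dilactone is strained, or only E/Z isomerisation may occur. The fallback sets out from 4 and returns at 11. Steglich esterification of 4 with (1R,2S,5R)-menthol gives (1R,2S,5R)-menthyl (E)-3-[4-(benzyloxy)-3-methoxyphenyl]prop-2-enoate F6. Intermolecular triplet-sensitised dimerisation (same iridium sensitiser, 0.2 M) gives the head-to-head all-trans dimers as two diastereomers. The dimenthyl (1S,2S,3R,4R)-3,4-bis[4-(benzyloxy)-3-methoxyphenyl]cyclobutane-1,2-dicarboxylate F7 is separated from the other by chromatography or crystallisation. F7 is taken through the conditions of step 4 to the dimenthyl (1R,2S,3S)-aryltetralin-2,3-dicarboxylate F8. LiAlH4 reduction of F8 gives 11.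

3. Step 5. Reduction of the hindered ten-membered dilactone may stall at lactol or hydroxy-ester stages, with aluminium-alkoxide-mediated translactonisation. The fallback sets out from 10 and returns at 11. Transesterification with K2CO3 in MeOH removes the template first and gives dimethyl (1R,2S,3S)-7-(benzyloxy)-1-[4-(benzyloxy)-3-methoxyphenyl]-6-methoxy-1,2,3,4-tetrahydronaphthalene-2,3-dicarboxylate F9. The trans,trans arrangement is the thermodynamic one, so it survives the basic medium. F9 is then reduced with LiBH4 in THF/MeOH to 11.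

**Further compounds**
F1 | step 4 | [(1S,2S,3R,4R)-3,4-bis(4-benzyloxy-3-methoxyphenyl)cyclobutane-1,2-diyl]dimethanol | COc1cc([C@@H]2[C@@H](c3ccc(OCc4ccccc4)c(OC)c3)[C@H](CO)[C@H]2CO)ccc1OCc1ccccc1
F2 | step 4 | [(1S,2S,3R,4R)-3,4-bis(4-hydroxy-3-methoxyphenyl)cyclobutane-1,2-diyl]dimethanol | COc1cc([C@@H]2[C@@H](c3ccc(O)c(OC)c3)[C@H](CO)[C@H]2CO)ccc1O
F3 | step 4 | (2S,3S)-bis(quinone methide): 4,4'-[(2S,3S)-2,3-bis(hydroxymethyl)butane-1,4-diylidene]bis(2-methoxycyclohexa-2,5-dien-1-one) (not isolated) | COC1=CC(=C[C@H](CO)[C@H](C=C2C=CC(=O)C(OC)=C2)CO)C=CC1=O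
F4 | step 4 | (7R,7'R,8S,8'S)-pinoresinol | COc1cc([C@@H]2OC[C@H]3[C@H](c4ccc(O)c(OC)c4)OC[C@@H]23)ccc1O
F5 | step 4 | (7R,8S,8'S)-lariciresinol [(2R,3S,4S)-2-(4-hydroxy-3-methoxyphenyl)-4-(4-hydroxy-3-methoxybenzyl)tetrahydrofuran-3-yl]methanol | COc1cc([C@@H]2OC[C@@H](Cc3ccc(O)c(OC)c3)[C@H]2CO)ccc1O
F6 | step 3 | (1R,2S,5R)-menthyl (E)-3-[4-(benzyloxy)-3-methoxyphenyl]prop-2-enoate | COc1cc(/C=C/C(=O)O[C@@H]2C[C@H](C)CC[C@H]2C(C)C)ccc1OCc1ccccc1
F7 | step 3 | di[(1R,2S,5R)-menthyl] (1S,2S,3R,4R)-3,4-bis[4-(benzyloxy)-3-methoxyphenyl]cyclobutane-1,2-dicarboxylate | COc1cc([C@@H]2[C@@H](c3ccc(OCc4ccccc4)c(OC)c3)[C@H](C(=O)O[C@@H]3C[C@H](C)CC[C@H]3C(C)C)[C@H]2C(=O)O[C@@H]2C[C@H](C)CC[C@H]2C(C)C)ccc1OCc1ccccc1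
F8 | step 3 | di[(1R,2S,5R)-menthyl] (1R,2S,3S)-7-(benzyloxy)-1-[4-(benzyloxy)-3-methoxyphenyl]-6-methoxy-1,2,3,4-tetrahydronaphthalene-2,3-dicarboxylate | COc1cc([C@@H]2c3cc(OCc4ccccc4)c(OC)cc3C[C@H](C(=O)O[C@@H]3C[C@H](C)CC[C@H]3C(C)C)[C@H]2C(=O)O[C@@H]2C[C@H](C)CC[C@H]2C(C)C)ccc1OCc1ccccc1
F9 | step 5 | dimethyl (1R,2S,3S)-7-(benzyloxy)-1-[4-(benzyloxy)-3-methoxyphenyl]-6-methoxy-1,2,3,4-tetrahydronaphthalene-2,3-dicarboxylate | COc1cc([C@@H]2c3cc(OCc4ccccc4)c(OC)cc3C[C@H](C(=O)OC)[C@H]2C(=O)OC)ccc1OCc1ccccc1
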